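**Retrosynthetic overview**
1. The target comes from hydrogenation of its 6,7-didehydro derivative, whose nine-membered keto-lactam comes from O2 cleavage of the C1=C9a bond of a tetracyclic enamine (tuberostemonine skeleton at the enamine level), made and cleaved in one flask.
2. Ring A comes from aza-annulation of a tricyclic cyclic ketimine with (Z)-1,4-dichlorobut-2-ene (N4–C5, then C8–C9).
3. Ring C, with cis-fused lactone D, comes from an intramolecular aza-ene (imine Michael) closure C1→C12 of a 1-pyrroline onto its pendant α-methylbutenolide; ring B comes from amine/ketone condensation.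
4. The acyclic amino ketone comes from an acid (organocatalytic vinylogous Mukaiyama–Michael; sets C10, C11) and an iodide (vinylogous Mannich, then hydrogenation; sets C3, C18, C20); both lactones derive from one silyloxyfuran.
5. Order of ring formation: D (as butenolide) and E, then B, then C, then A, then the nine-membered ring.

Assumption: the SMILES is taken as drawn, i.e. (3S,9R,10R,11S,12S,13S,18S,20S) in Stemona numbering (N4, C9a; ring A azepane, ring B pyrrolidine, ring C carbocycle, lactone D on C11/C12, lactone E on C3; the compound is the 1,9a-seco-1,9a-dioxo derivative of the tuberostemonine skeleton), and this numbering is used below.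

**Route**

Step 1
Reactants: 1 3-methylfuran-2(5H)-one
Product: 2 3-methyl-2-(trimethylsilyloxy)furan
Conditions: TMSCl, Et3N, CH2Cl2, 0 °C to rt; distil
Reagents that add atoms: chlorotrimethylsilane, C[Si](C)(C)Cl
Why: Soft enolisation and O-silylation of the butenolide give the aromatic 2-silyloxyfuran (silyl dienol ether formation), and no stereocentre is involved.

Step 2
Reactants: 2 3-methyl-2-(trimethylsilyloxy)furan; 3 (E)-pent-2-enal
Product: 4 (3R)-3-[(2S)-4-methyl-5-oxo-2,5-dihydrofuran-2-yl]pentanal
Conditions: (2S,5S)-5-benzyl-2-tert-butyl-3-methylimidazolidin-4-one (20 mol %), 2,4-dinitrobenzoic acid (20 mol %), H2O (2 equiv), CH2Cl2, −70 °C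
Reagents that add atoms: none
Why: Iminium-ion organocatalysis (vinylogous Mukaiyama–Michael addition): the benzyl group of the catalyst shields one face of the E-iminium ion so that furan C5 adds to the open face of C10 (10R, the same facial sense as other π-nucleophiles with this catalyst), and the acid co-catalyst/solvent pair is the one chosen for the diastereomer with lactone oxygen and ethyl syn (11S).

Step 3
Reactants: 4 (3R)-3-[(2S)-4-methyl-5-oxo-2,5-dihydrofuran-2-yl]pentanal
Product: 5 (3R)-3-[(2S)-4-methyl-5-oxo-2,5-dihydrofuran-2-yl]pentanoic acid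
Conditions: NaClO2, NaH2PO4, 2-methylbut-2-ene, t-BuOH/H2O, 0 °C to rt
Reagents that add atoms: sodium chlorite, [Na+].[O-]Cl=O
Why: Pinnick oxidation converts the aldehyde to the acid under buffered, weakly acidic conditions that leave the base-sensitive butenolide and both stereocentres untouched.

Step 4
Reactants: 6 3-(benzyloxy)propanal; 7 (R)-2-methylpropane-2-sulfinamide
Product: 8 (R,E)-N-[3-(benzyloxy)propylidene]-2-methylpropane-2-sulfinamide
Conditions: CuSO4 (anhydrous), CH2Cl2, rt
Reagents that add atoms: none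
Why: Ellman condensation of aldehyde and sulfinamide with a dehydrating agent gives the E-sulfinimine, and the sulfur stereocentre is carried in from 7.

Step 5
Reactants: 8 (R,E)-N-[3-(benzyloxy)propylidene]-2-methylpropane-2-sulfinamide; 2 3-methyl-2-(trimethylsilyloxy)furan
Product: 9 (R)-N-{(1S)-3-(benzyloxy)-1-[(2S)-4-methyl-5-oxo-2,5-dihydrofuran-2-yl]propyl}-2-methylpropane-2-sulfinamide
Conditions: TMSOTf (0.5 equiv), CH2Cl2, −78 °C; aq. NaHCO3
Reagents that add atoms: none
Why: Lewis-acid-promoted vinylogous Mannich addition through an open transition state, in which furan C5 attacks the imine face anti to the tert-butyl group of the s-cis sulfinimine (3S) and the syn (threo) N/O relationship to C18 (18S) follows the known syn preference of 3-methyl-2-silyloxyfurans with N-sulfinyl aldimines.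

Step 6
Reactants: 9 (R)-N-{(1S)-3-(benzyloxy)-1-[(2S)-4-methyl-5-oxo-2,5-dihydrofuran-2-yl]propyl}-2-methylpropane-2-sulfinamide
Product: 10 (R)-N-{(1S)-3-hydroxy-1-[(2S,4S)-4-methyl-5-oxooxolan-2-yl]propyl}-2-methylpropane-2-sulfinamide
Conditions: H2 (4 bar), Pd(OH)2/C, EtOH, rt
Reagents that add atoms: none
Why: Heterogeneous hydrogenation adds H2 to the butenolide face opposite the C18 side chain, which puts the C20 methyl cis to it (20S), and the same catalyst removes the benzyl ether by hydrogenolysis.

Step 7
Reactants: 10 (R)-N-{(1S)-3-hydroxy-1-[(2S,4S)-4-methyl-5-oxooxolan-2-yl]propyl}-2-methylpropane-2-sulfinamide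
Product: 12 (R)-N-{(1S)-3-iodo-1-[(2S,4S)-4-methyl-5-oxooxolan-2-yl]propyl}-2-methylpropane-2-sulfinamide, via mesylate 11 (not isolated)
Conditions: MsCl, Et3N, CH2Cl2, 0 °C; then NaI, acetone, 55 °C
Reagents that add atoms: sodium iodide, [Na+].[I-]; methanesulfonyl chloride, CS(=O)(=O)Cl (its atoms are held only in 11)
Why: Sulfonylation followed by Finkelstein displacement (SN2 at the primary carbon) avoids phosphine reagents that could deoxygenate the sulfinamide, and no stereocentre is touched.

Step 8
Reactants: 5 (3R)-3-[(2S)-4-methyl-5-oxo-2,5-dihydrofuran-2-yl]pentanoic acid; 12 (R)-N-{(1S)-3-iodo-1-[(2S,4S)-4-methyl-5-oxooxolan-2-yl]propyl}-2-methylpropane-2-sulfinamide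
Product: 15 (R)-N-{(1S,6R)-6-[(2S)-4-methyl-5-oxo-2,5-dihydrofuran-2-yl]-1-[(2S,4S)-4-methyl-5-oxooxolan-2-yl]-4-oxooctyl}-2-methylpropane-2-sulfinamide, via acid chloride 13 (not isolated), via alkylzinc iodide 14 (not isolated)
Conditions: 5, 1-chloro-N,N,2-trimethylprop-1-en-1-amine, CH2Cl2, 0 °C; 12, Zn dust (TMSCl-activated), DMF, rt; combine, PdCl2(PPh3)2 (5 mol %), THF, 0 °C to rt
Reagents that add atoms: 1-chloro-N,N,2-trimethylprop-1-en-1-amine, CC(C)=C(Cl)N(C)C (its Cl is held only in 13); zinc, [Zn] (held only in 14)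
Why: Zinc insertion gives a functional-group-tolerant alkylzinc iodide that is acylated under palladium catalysis by an acid chloride made without HCl (Negishi-type acylation, as used for amino-acid-derived zinc reagents), so lactone, butenolide, sulfinamide and all stereocentres are left unchanged.

Step 9
Reactants: 15 (R)-N-{(1S,6R)-6-[(2S)-4-methyl-5-oxo-2,5-dihydrofuran-2-yl]-1-[(2S,4S)-4-methyl-5-oxooxolan-2-yl]-4-oxooctyl}-2-methylpropane-2-sulfinamide
Product: 18 tricyclic ketimine (rings B/C/D closed; N4=C9a; H1/H11/H12 cis; 13-methyl trans to C1; C9 still CH2; lactone E on C3), via ammonium chloride 16 (not isolated), via 1-pyrroline 17 (not isolated)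
Conditions: HCl (4 M in dioxane), MeOH, 0 °C; aq. NaHCO3, CH2Cl2; then PhMe, 90 °C, argon
Reagents that add atoms: hydrogen chloride, Cl (its chloride is held only in 16)
Why: Proposed new method: acid removes the sulfinyl group, the freed γ-amino ketone closes to 1-pyrroline 17 (ring B), and on heating its secondary enamine tautomer (N4–H, C9a=C1) adds through C1 to C12 of the tethered butenolide in an intramolecular aza-ene reaction that is the biosynthetic C1–C12 bond formation; the chair-like transition state with equatorial ethyl and equatorial C11–O enforces the cis ring fusion (H11/H12 cis) and hands the N–H suprafacially to C13 on the face of the new C1–C12 bond, which leaves the 13-methyl trans to C1 as in the target; the closest known reaction type is the aza-ene Michael addition of ketimines to electron-poor alkenes with internal N-to-C proton transfer.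

Step 10
Reactants: 18 tricyclic ketimine; 19 (Z)-1,4-dichlorobut-2-ene
Product: 24 6,7-didehydro derivative of the target (nine-membered keto-lactam; cis C6=C7 in ring A), via N-chlorobutenyl iminium chloride 20 (not isolated), via didehydro tetracyclic iminium chloride 21 (not isolated), via didehydro tetracyclic enamine 22 (not isolated), via dioxetane 23 (not isolated)
Conditions: 19 (3 equiv), NaI (10 mol %), MeCN, 50 °C, wash salt with Et2O; i-Pr2NEt (3 equiv), MeCN (0.01 M), 60 °C, argon; Et2O, filter; then O2, 5,10,15,20-tetraphenylporphyrin (1 mol %), visible light, CH2Cl2, −40 °C to rt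
Reagents that add atoms: dioxygen, O=O
Why: Proposed new method: the imine nitrogen of 18 is allylated by 19 to iminium 20, base forms its enamines, and the C9=C9a tautomer closes ring A by allylic SN2 at C8 in a 7-(enolendo)-exo-tet mode that the cis alkene pre-organises, while alkylation at C1 would give an anti-Bredt bridgehead iminium, SN2′ closure to a five-membered ring is a disfavoured 5-(enolendo)-exo-trig process and N-allylation of the enamine to a spiro 2,5-dihydropyrrolium salt is reversible because allylic enammonium salts are allylating agents that halide re-opens; C9 then equilibrates through iminium/enamine exchange to the trans-diequatorial C8/ethyl arrangement of the target, loss of H1 gives the tetrasubstituted C1=C9a enamine 22, and singlet oxygen adds [2+2] to this electron-rich alkene, far faster than it reacts with the cis-disubstituted C6=C7 alkene, to give dioxetane 23 whose cycloreversion cuts C1–C9a into the C1 ketone and the C9a lactam, which is the nine-membered ring and the oxidative enamine cleavage assumed for the biosynthesis; the closest known reaction types are endocyclic enamine synthesis by N-/C-alkylation of cyclic imines with dihalides, the N-to-C transfer of allyl groups in enamine alkylation and the dioxetane cleavage of enamines by singlet oxygen.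

Step 11
Reactants: 24 6,7-didehydro derivative of the target
Product: 25 target
Conditions: H2 (1 atm), Pd/C (10 %), EtOAc, rt
Reagents that add atoms: none
Why: Heterogeneous catalytic hydrogenation adds H2 to the isolated cis-disubstituted C6=C7 alkene of ring A under conditions that leave the ketone, the lactam and both lactones untouched, and no stereocentre is formed or disturbed.

**Compound list**

1 | 3-methylfuran-2(5H)-one | CC1=CCOC1=O | starting material
2 | 3-methyl-2-(trimethylsilyloxy)furan | Cc1ccoc1O[Si](C)(C)C | intermediate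
3 | (E)-pent-2-enal | CC/C=C/C=O | starting material
4 | (3R)-3-[(2S)-4-methyl-5-oxo-2,5-dihydrofuran-2-yl]pentanal | O=CC[C@@H](CC)[C@@H]1OC(=O)C(C)=C1 | intermediate
5 | (3R)-3-[(2S)-4-methyl-5-oxo-2,5-dihydrofuran-2-yl]pentanoic acid | OC(=O)C[C@@H](CC)[C@@H]1OC(=O)C(C)=C1 | intermediate
6 | 3-(benzyloxy)propanal | O=CCCOCc1ccccc1 | starting material
7 | (R)-2-methylpropane-2-sulfinamide | CC(C)(C)[S@@](=O)N | starting material
8 | (R,E)-N-[3-(benzyloxy)propylidene]-2-methylpropane-2-sulfinamide | CC(C)(C)[S@@](=O)/N=C/CCOCc1ccccc1 | intermediate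
9 | (R)-N-{(1S)-3-(benzyloxy)-1-[(2S)-4-methyl-5-oxo-2,5-dihydrofuran-2-yl]propyl}-2-methylpropane-2-sulfinamide | CC(C)(C)[S@@](=O)N[C@@H](CCOCc1ccccc1)[C@@H]1C=C(C)C(=O)O1 | intermediate
10 | (R)-N-{(1S)-3-hydroxy-1-[(2S,4S)-4-methyl-5-oxooxolan-2-yl]propyl}-2-methylpropane-2-sulfinamide | CC(C)(C)[S@@](=O)N[C@@H](CCO)[C@@H]1C[C@H](C)C(=O)O1 | intermediate
11 | methanesulfonate of 10 (not isolated) | CC(C)(C)[S@@](=O)N[C@@H](CCOS(C)(=O)=O)[C@@H]1C[C@H](C)C(=O)O1 | intermediate
12 | (R)-N-{(1S)-3-iodo-1-[(2S,4S)-4-methyl-5-oxooxolan-2-yl]propyl}-2-methylpropane-2-sulfinamide | CC(C)(C)[S@@](=O)N[C@@H](CCI)[C@@H]1C[C@H](C)C(=O)O1 | intermediate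
13 | (3R)-3-[(2S)-4-methyl-5-oxo-2,5-dihydrofuran-2-yl]pentanoyl chloride (not isolated) | ClC(=O)C[C@@H](CC)[C@@H]1OC(=O)C(C)=C1 | intermediate
14 | alkylzinc iodide from 12 (Zn in place of the C–I bond; not isolated) | CC(C)(C)[S@@](=O)N[C@@H](CC[Zn]I)[C@@H]1C[C@H](C)C(=O)O1 | intermediate
15 | (R)-N-{(1S,6R)-6-[(2S)-4-methyl-5-oxo-2,5-dihydrofuran-2-yl]-1-[(2S,4S)-4-methyl-5-oxooxolan-2-yl]-4-oxooctyl}-2-methylpropane-2-sulfinamide | CC(C)(C)[S@@](=O)N[C@@H](CCC(=O)C[C@@H](CC)[C@@H]1OC(=O)C(C)=C1)[C@@H]2C[C@H](C)C(=O)O2 | intermediate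
16 | (1S,6R)-6-[(2S)-4-methyl-5-oxo-2,5-dihydrofuran-2-yl]-1-[(2S,4S)-4-methyl-5-oxooxolan-2-yl]-4-oxooctan-1-aminium chloride (not isolated) | [Cl-].[NH3+][C@@H](CCC(=O)C[C@@H](CC)[C@@H]1OC(=O)C(C)=C1)[C@@H]2C[C@H](C)C(=O)O2 | intermediate
17 | (3S,5S)-3-methyl-5-[(2S)-5-{(2R)-2-[(2S)-4-methyl-5-oxo-2,5-dihydrofuran-2-yl]butyl}-3,4-dihydro-2H-pyrrol-2-yl]oxolan-2-one (not isolated) | CC[C@H](CC1=N[C@@H](CC1)[C@@H]2C[C@H](C)C(=O)O2)[C@@H]3OC(=O)C(C)=C3 | intermediate
18 | tricyclic ketimine: ring B 1-pyrroline (N4=C9a) fused at C1–C9a to ring C, closed by the C1–C12 bond; lactone D cis-fused on C11/C12 with H1, H11 and H12 cis and the 13-methyl trans to C1; ethyl on C10 trans to the C11 oxygen; C9 is CH2; lactone E on C3 | CC[C@H]1[C@@H]2OC(=O)[C@@H](C)[C@@H]2[C@@H]3C[C@@H]([C@@H]4C[C@H](C)C(=O)O4)N=C3C1 | intermediate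
19 | (Z)-1,4-dichlorobut-2-ene | ClC/C=C\CCl | starting material
20 | N-[(Z)-4-chlorobut-2-enyl] iminium chloride of 18 (not isolated) | CC[C@H]1[C@@H]2OC(=O)[C@@H](C)[C@@H]2[C@@H]3C[C@@H]([C@@H]4C[C@H](C)C(=O)O4)[N+](C/C=C\CCl)=C3C1.[Cl-] | intermediate
21 | 6,7-didehydro tetracyclic iminium chloride (ring A closed by C8–C9; N4=C9a; C8 trans to ethyl; cis C6=C7; not isolated) | CC[C@H]1[C@@H]2OC(=O)[C@@H](C)[C@@H]2[C@@H]3C[C@@H]([C@@H]4C[C@H](C)C(=O)O4)[N+]5=C3[C@@H]1C/C=C\C5.[Cl-] | intermediate
22 | 6,7-didehydro tetracyclic enamine (tuberostemonine skeleton with C1=C9a and cis C6=C7; not isolated) | CC[C@H]1[C@@H]2OC(=O)[C@@H](C)[C@@H]2C3=C4[C@@H]1C/C=C\CN4[C@@H](C3)[C@@H]5C[C@H](C)C(=O)O5 | intermediate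
23 | 1,9a-dioxetane of 22 (configuration at C1/C9a not assigned, either face collapses to 24; not isolated) | CC[C@H]1[C@@H]2OC(=O)[C@@H](C)[C@@H]2C36C[C@@H]([C@@H]5C[C@H](C)C(=O)O5)N4C/C=C\C[C@H]1C34OO6 | intermediate
24 | 6,7-didehydro derivative of the target (the target with a cis C6=C7 double bond in ring A; all eight stereocentres as in the target) | CC[C@H]1[C@@H]2OC(=O)[C@@H](C)[C@@H]2C(=O)C[C@@H]([C@@H]2C[C@H](C)C(=O)O2)N2C/C=C\C[C@H]1C2=O | intermediate
25 | target, (3S,9R,10R,11S,12S,13S,18S,20S) | CC[C@H]1[C@@H]2OC(=O)[C@@H](C)[C@@H]2C(=O)C[C@@H]([C@@H]2C[C@H](C)C(=O)O2)N2CCCC[C@H]1C2=O | target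

**Totals**

Total steps: 11. Longest linear sequence: 8 (steps 4–11 from 6; the branch of steps 1–3 joins at step 8).

**Three steps most likely to fail**

Most at risk is step 10. The enamine nitrogen can close onto the allylic chloride to a spiro 2,5-dihydropyrrolium salt faster than C9 closes the seven-membered ring, and the return from that salt rests on halide re-opening. In addition, C9 rests on equilibration, and the C9=C9a enamine tautomer could be cleaved instead of C1=C9a. The fallback for step 10 sets out from compound 18 and comes back to the route at compound 22; it makes the C8–C9 and N4–C5 bonds between molecules and closes ring A by metathesis. Compound 18 is allylated on carbon with allyl methyl carbonate and Pd(PPh3)4 (5 mol %, THF, 50 °C), where zerovalent palladium keeps N-allylation reversible so that the allyl group settles on the CH2 carbon C9 trans to the ethyl group, to give the 9-allyl tricyclic ketimine F1. Allyl bromide (MeCN, 50 °C) then gives the N,9-diallyl iminium bromide F2. The second-generation Grubbs catalyst (5 mol %, CH2Cl2, 40 °C) closes ring A with loss of ethene to the 6,7-didehydro tetracyclic iminium bromide F3. i-Pr2NEt deprotonates it to enamine 22, which is photo-oxygenated as in step 10 and carried through step 11.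

Second is step 9. The imine nitrogen could add to the butenolide instead of C1, the α-methylbutenolide is a sluggish acceptor, and the C13 configuration depends on the internal proton transfer. The fallback for step 9 sets out from compound 3 and comes back to the route at compound 18; it closes ring C onto an unsubstituted butenolide and brings in the C13 methyl afterwards. Compound 3 and commercial 2-(trimethylsilyloxy)furan, under the conditions of step 2, give (3R)-3-[(2S)-5-oxo-2,5-dihydrofuran-2-yl]pentanal F4. Pinnick oxidation gives (3R)-3-[(2S)-5-oxo-2,5-dihydrofuran-2-yl]pentanoic acid F5, the chloro-enamine of step 8 gives (3R)-3-[(2S)-5-oxo-2,5-dihydrofuran-2-yl]pentanoyl chloride F6, and coupling with 14 as in step 8 gives the 13-nor sulfinyl amino ketone F7. HCl in MeOH gives the 13-nor amino ketone hydrochloride F8, NaHCO3 gives the 13-nor 1-pyrroline F9, and heating closes ring C onto the more reactive butenolide to the 13-nor tricyclic ketimine F10, in which no C13 stereocentre is formed. LiN(SiMe3)2 (1.05 equiv, THF, −78 °C) and then MeI methylate the enolate of the less hindered lactone D from its convex face, as is standard for stenine-type lactones, and give 18.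

Third is step 8. It is the only fragment union, and it needs an alkylzinc next to a free sulfinamide N–H and an acid chloride that carries a butenolide. The fallback for step 8 sets out from compounds 4 and 12 and comes back to the route at compound 15; it joins the fragments at the aldehyde oxidation level. Iodide 12 is added to aldehyde 4 as its alkylchromium reagent (CrCl2, cobalt phthalocyanine C32H16CoN8 as catalyst, DMF, rt; chemoselective for aldehydes over lactones) to give the C9a secondary alcohol F11 as a mixture of carbinol epimers. Dess–Martin periodinane then gives 15, and step 3 is no longer needed.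

**Further compounds**

F1 | step 10 | 9-allyl tricyclic ketimine | CC[C@H]1[C@@H]2OC(=O)[C@@H](C)[C@@H]2[C@@H]3C[C@@H]([C@@H]4C[C@H](C)C(=O)O4)N=C3[C@@H]1CC=C
F2 | step 10 | N,9-diallyl iminium bromide | CC[C@H]1[C@@H]2OC(=O)[C@@H](C)[C@@H]2[C@@H]3C[C@@H]([C@@H]4C[C@H](C)C(=O)O4)[N+](CC=C)=C3[C@@H]1CC=C.[Br-]
F3 | step 10 | 6,7-didehydro tetracyclic iminium bromide | CC[C@H]1[C@@H]2OC(=O)[C@@H](C)[C@@H]2[C@@H]3C[C@@H]([C@@H]4C[C@H](C)C(=O)O4)[N+]5=C3[C@@H]1C/C=C\C5.[Br-]
F4 | step 9 | (3R)-3-[(2S)-5-oxo-2,5-dihydrofuran-2-yl]pentanal | O=CC[C@@H](CC)[C@@H]1OC(=O)C=C1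
F5 | step 9 | (3R)-3-[(2S)-5-oxo-2,5-dihydrofuran-2-yl]pentanoic acid | OC(=O)C[C@@H](CC)[C@@H]1OC(=O)C=C1
F6 | step 9 | (3R)-3-[(2S)-5-oxo-2,5-dihydrofuran-2-yl]pentanoyl chloride | ClC(=O)C[C@@H](CC)[C@@H]1OC(=O)C=C1
F7 | step 9 | 13-nor sulfinyl amino ketone | CC(C)(C)[S@@](=O)N[C@@H](CCC(=O)C[C@@H](CC)[C@@H]1OC(=O)C=C1)[C@@H]2C[C@H](C)C(=O)O2
F8 | step 9 | 13-nor amino ketone hydrochloride | [Cl-].[NH3+][C@@H](CCC(=O)C[C@@H](CC)[C@@H]1OC(=O)C=C1)[C@@H]2C[C@H](C)C(=O)O2
F9 | step 9 | 13-nor 1-pyrroline | CC[C@H](CC1=N[C@@H](CC1)[C@@H]2C[C@H](C)C(=O)O2)[C@@H]3OC(=O)C=C3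
F10 | step 9 | 13-nor tricyclic ketimine | CC[C@H]1[C@@H]2OC(=O)C[C@@H]2[C@@H]3C[C@@H]([C@@H]4C[C@H](C)C(=O)O4)N=C3C1
F11 | step 8 | C9a secondary alcohol | CC(C)(C)[S@@](=O)N[C@@H](CCC(O)C[C@@H](CC)[C@@H]1OC(=O)C(C)=C1)[C@@H]2C[C@H](C)C(=O)O2
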